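Everything rests on cutting the unactivated polymethylene chain between C7′ and C8′ of the 14-oxopentadecyl side chain (numbered from oxolane carbon C2): two methylene carbons of like polarity, remote from both the C14′ ketone and the lactone ring with its C2, C3 and C4 stereocentres. Each is traced back to a carboxyl group: a mixed Kolbe electrolysis unites 8-oxononanoic acid with an ω-carboxyheptyl γ-lactone that already holds all three stereocentres and the ring carboxyl as tert-butyl ester, forming the C7′–C8′ bond in one anodic operation with loss of two CO2. The lactone acid arises from Noyori reduction, Fráter–Seebach allylation, double ozonolysis and trans-selective methylation.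

Key step: step 6

Remark: 8-oxononanoic acid is taken as a purchasable keto acid; metal enolates, ozonides and anode-generated radicals are regarded as transient species within a step, so only the lactol aldehyde carried crude through step 4 is numbered as a non-isolated compound.

Step 1
Reactants: 1 tert-butyl 3-oxobutanoate; 2 8-bromooct-1-ene
Product: 3 tert-butyl 3-oxododec-11-enoate
Conditions: NaH, THF, 0 °C; n-BuLi, 0 °C; then 2, 0 °C → rt; aq. NH4Cl
Reagents that add atoms: none
Why: Huckin–Weiler dianion alkylation, in which the more basic terminal (γ) carbanion of the acetoacetate dianion displaces the primary bromide by SN2 and the 1,3-dicarbonyl unit stays intact; no stereocentre is formed.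

Step 2
Reactants: 3 tert-butyl 3-oxododec-11-enoate
Product: 4 tert-butyl (3S)-3-hydroxydodec-11-enoate
Conditions: RuCl2[(S)-BINAP] (0.5 mol%), H2 (4 bar), MeOH, 50 °C
Reagents that add atoms: none
Why: Noyori asymmetric hydrogenation, in which the β-keto ester chelates the Ru–(S)-BINAP centre and hydride is delivered to one carbonyl face to set C3 as (S) (the same sense in which (R)-BINAP gives (R)-3-hydroxybutanoates), while at low hydrogen pressure the non-chelating terminal alkene should stay untouched.

Step 3
Reactants: 4 tert-butyl (3S)-3-hydroxydodec-11-enoate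
Product: 5 tert-butyl (2S,3S)-3-hydroxy-2-(prop-2-en-1-yl)dodec-11-enoate
Conditions: LDA (2.2 equiv), THF, −78 → −20 °C; allyl bromide, DMPU, −78 → −20 °C
Reagents that add atoms: allyl bromide (3-bromoprop-1-ene), C=CCBr
Why: Fráter–Seebach alkylation, in which the lithium alkoxide/ester enolate dianion forms a six-membered chelate and allyl bromide enters on the face opposite the C3 alkyl chain, setting C2 as (S), anti to the hydroxyl, which is the relationship that becomes 2,3-cis on the lactone ring.

Step 4
Reactants: 5 tert-butyl (2S,3S)-3-hydroxy-2-(prop-2-en-1-yl)dodec-11-enoate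
Product: 7 8-[(2S,3S)-3-(tert-butoxycarbonyl)-5-oxooxolan-2-yl]octanoic acid, via lactol aldehyde 6 (not isolated)
Conditions: O3, CH2Cl2, −78 °C; Me2S, −78 °C → rt; concentrate; then Jones reagent (CrO3, H2SO4, H2O), acetone, 0 °C
Reagents that add atoms: ozone, [O-][O+]=O; chromic acid (Jones reagent), O[Cr](=O)(=O)O; water, O
Why: Double ozonolysis cleaves both monosubstituted alkenes, the aldehyde born from the allyl group is trapped by the secondary hydroxyl as the five-membered lactol, and Jones oxidation then takes the lactol to the γ-lactone and the chain aldehyde to the carboxylic acid under acidic conditions that should leave the tert-butyl ester and both stereocentres unchanged.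

Step 5
Reactants: 7 8-[(2S,3S)-3-(tert-butoxycarbonyl)-5-oxooxolan-2-yl]octanoic acid
Product: 8 8-[(2S,3S,4S)-3-(tert-butoxycarbonyl)-4-methyl-5-oxooxolan-2-yl]octanoic acid
Conditions: LiHMDS (2.2 equiv), THF, −78 °C; MeI, −78 → −40 °C; aq. citric acid
Reagents that add atoms: iodomethane, CI
Why: Enolate alkylation of a dianion, in which the first equivalent of base forms the remote lithium carboxylate, the second removes a proton from the more acidic and less hindered lactone C4 methylene and not from the C3 methine, and iodomethane attacks the enolate face opposite the cis-disposed C2 alkyl and C3 ester groups, setting C4 as (S), trans to the ester.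

Step 6
Reactants: 8 8-[(2S,3S,4S)-3-(tert-butoxycarbonyl)-4-methyl-5-oxooxolan-2-yl]octanoic acid; 9 8-oxononanoic acid
Product: 10 tert-butyl (2S,3S,4S)-4-methyl-5-oxo-2-(14-oxopentadecyl)oxolane-3-carboxylate
Conditions: 9 (6 equiv), KOH (5 mol% of total acid), MeOH, Pt anode, Pt cathode, undivided cell, constant current (about 0.15 A cm−2), 40 °C
Reagents that add atoms: none
Why: Mixed Kolbe electrolysis: the carboxylates of 8 and 9 are oxidised at the platinum anode, lose CO2 and give two primary alkyl radicals (the lactone-bearing heptyl radical and the 7-oxooctyl radical) that combine in the dense radical layer at the electrode to form the C7′–C8′ bond of the side chain. The closest known reaction type is the classical anodic cross-coupling of two unbranched fatty acids, in which remote ketones, esters and lactones are spectators. No ring is closed and no stereocentre is formed; C2, C3 and C4 lie at least seven bonds from the radical centre, and the weakly acidic methanol (only a few per cent of the acid neutralised) should neither epimerise them nor open the lactone. The step needs cross- over homo-coupling, which a several-fold excess of the cheap acid 9 secures statistically, the main by-product then being the readily separated symmetrical diketone from 9. It also needs radical over cation (Hofer–Moest) chemistry, which is secured by both carboxyl groups being primary and unbranched at the α-carbon, by the smooth platinum anode and by the high current density. The only carboxyl that would take the cation path, the α-branched ring acid at C3, is masked as the tert-butyl ester, which is inert at the anode.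

Step 7
Reactants: 10 tert-butyl (2S,3S,4S)-4-methyl-5-oxo-2-(14-oxopentadecyl)oxolane-3-carboxylate
Product: 11 (2S,3S,4S)-4-methyl-5-oxo-2-(14-oxopentadecyl)oxolane-3-carboxylic acid
Conditions: TFA, CH2Cl2, 0 °C → rt
Reagents that add atoms: none
Why: Acidolysis of the tert-butyl ester through the tert-butyl cation (E1 loss of isobutene) frees the ring carboxylic acid without base, so the epimerisable C3 and C4 centres, the lactone and the methyl ketone should be unaffected.

Compound list
1 | tert-butyl 3-oxobutanoate (tert-butyl acetoacetate) | CC(=O)CC(=O)OC(C)(C)C | starting material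
2 | 8-bromooct-1-ene | C=CCCCCCCBr | starting material
3 | tert-butyl 3-oxododec-11-enoate | C=CCCCCCCCC(=O)CC(=O)OC(C)(C)C | intermediate
4 | tert-butyl (3S)-3-hydroxydodec-11-enoate | C=CCCCCCCC[C@H](O)CC(=O)OC(C)(C)C | intermediate
5 | tert-butyl (2S,3S)-3-hydroxy-2-(prop-2-en-1-yl)dodec-11-enoate | C=CCCCCCCC[C@H](O)[C@H](CC=C)C(=O)OC(C)(C)C | intermediate
6 | lactol aldehyde: tert-butyl (2S,3S)-5-hydroxy-2-(8-oxooctyl)oxolane-3-carboxylate, both C5 anomers | O=CCCCCCCC[C@@H]1OC(O)C[C@@H]1C(=O)OC(C)(C)C | intermediate (not isolated)
7 | 8-[(2S,3S)-3-(tert-butoxycarbonyl)-5-oxooxolan-2-yl]octanoic acid | OC(=O)CCCCCCC[C@@H]1OC(=O)C[C@@H]1C(=O)OC(C)(C)C | intermediate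
8 | 8-[(2S,3S,4S)-3-(tert-butoxycarbonyl)-4-methyl-5-oxooxolan-2-yl]octanoic acid | OC(=O)CCCCCCC[C@@H]1OC(=O)[C@@H](C)[C@@H]1C(=O)OC(C)(C)C | intermediate
9 | 8-oxononanoic acid | CC(=O)CCCCCCC(=O)O | starting material
10 | tert-butyl (2S,3S,4S)-4-methyl-5-oxo-2-(14-oxopentadecyl)oxolane-3-carboxylate | CC(=O)CCCCCCCCCCCCC[C@@H]1OC(=O)[C@@H](C)[C@@H]1C(=O)OC(C)(C)C | intermediate
11 | (2S,3S,4S)-4-methyl-5-oxo-2-(14-oxopentadecyl)oxolane-3-carboxylic acid (alkyl and carboxyl cis, carboxyl and methyl trans) | CC(=O)CCCCCCCCCCCCC[C@@H]1OC(=O)[C@@H](C)[C@@H]1C(=O)O | target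

Total step count: 7. Longest linear sequence: 7 steps (1 and 2 to 11); 9 enters as a purchased partner in step 6.

Steps most likely to fail

Step 6. Homo-coupling of each acid and over-oxidation of the radicals to cations (methyl ethers and alkenes by the Hofer–Moest path) may leave too little cross-product. The fallback sets out from 8 and 9 and comes back at 10. Each acid is converted with N-hydroxyphthalimide and DIC (cat. DMAP, CH2Cl2) into its redox-active ester, 1,3-dioxoisoindolin-2-yl 8-[(2S,3S,4S)-3-(tert-butoxycarbonyl)-4-methyl-5-oxooxolan-2-yl]octanoate F1 and 1,3-dioxoisoindolin-2-yl 8-oxononanoate F2. A nickel-electrocatalytic doubly decarboxylative C(sp3)–C(sp3) cross-coupling of the two esters (NiCl2·6H2O, terpyridine ligand, silver-nanoparticle-coated cathode from AgNO3, Mg sacrificial anode, NMP, constant current, F2 in three-fold excess) should then give 10 by nickel-mediated reductive coupling in place of free radical–radical combination.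

Step 5. Deprotonation may stray to the C3 methine, which would lead to epimerisation to the trans-lactone or to β-elimination with ring opening, and the dilithio salt may aggregate and react sluggishly. The fallback sets out from 4 and comes back at 8, so that a neutral lactone is methylated before the chain carboxyl exists. Fráter–Seebach alkylation of 4 with methyl bromoacetate (COC(=O)CBr; LDA 2.2 equiv, THF/DMPU, −78 → −30 °C) should give 1-tert-butyl 4-methyl (2S)-2-[(1S)-1-hydroxydec-9-en-1-yl]butanedioate F3. Acid-catalysed lactonisation (cat. TsOH, CH2Cl2, rt) should give tert-butyl (2S,3S)-2-(non-8-en-1-yl)-5-oxooxolane-3-carboxylate F4. Methylation of its mono-enolate (LiHMDS 1.1 equiv, MeI, THF, −78 °C) should give tert-butyl (2S,3S,4S)-4-methyl-2-(non-8-en-1-yl)-5-oxooxolane-3-carboxylate F5, and oxidative cleavage of the terminal alkene (cat. RuCl3, NaIO4, CCl4/MeCN/H2O) returns 8.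

Step 2. Partial saturation or migration of the terminal double bond during the hydrogenation would give chain-modified material that cannot be separated. The fallback sets out from 1 and comes back at 7, with a silyl ether instead of the alkene as the latent chain carboxyl. 7-Bromoheptan-1-ol (OCCCCCCCBr) is silylated (TBSCl, imidazole, DMF) to [(7-bromoheptyl)oxy](tert-butyl)dimethylsilane F6, which alkylates the dianion of 1 (NaH, n-BuLi, THF) to tert-butyl 11-[(tert-butyldimethylsilyl)oxy]-3-oxoundecanoate F7. The now alkene-free keto ester is hydrogenated over Ru–(S)-BINAP to tert-butyl (3S)-11-[(tert-butyldimethylsilyl)oxy]-3-hydroxyundecanoate F8. Fráter–Seebach allylation gives tert-butyl (2S,3S)-11-[(tert-butyldimethylsilyl)oxy]-3-hydroxy-2-(prop-2-en-1-yl)undecanoate F9. Ozonolysis (Me2S work-up) gives the crude lactol tert-butyl (2S,3S)-2-{8-[(tert-butyldimethylsilyl)oxy]octyl}-5-hydroxyoxolane-3-carboxylate F10, and Jones oxidation, which also cleaves the primary silyl ether and oxidises the freed alcohol to the acid, gives 7.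

Further compounds
F1 | step 6 | 1,3-dioxoisoindolin-2-yl 8-[(2S,3S,4S)-3-(tert-butoxycarbonyl)-4-methyl-5-oxooxolan-2-yl]octanoate | O=C(CCCCCCC[C@@H]1OC(=O)[C@@H](C)[C@@H]1C(=O)OC(C)(C)C)ON1C(=O)c2ccccc2C1=O
F2 | step 6 | 1,3-dioxoisoindolin-2-yl 8-oxononanoate | CC(=O)CCCCCCC(=O)ON1C(=O)c2ccccc2C1=O
F3 | step 5 | 1-tert-butyl 4-methyl (2S)-2-[(1S)-1-hydroxydec-9-en-1-yl]butanedioate | C=CCCCCCCC[C@H](O)[C@H](CC(=O)OC)C(=O)OC(C)(C)C
F4 | step 5 | tert-butyl (2S,3S)-2-(non-8-en-1-yl)-5-oxooxolane-3-carboxylate | C=CCCCCCCC[C@@H]1OC(=O)C[C@@H]1C(=O)OC(C)(C)C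
F5 | step 5 | tert-butyl (2S,3S,4S)-4-methyl-2-(non-8-en-1-yl)-5-oxooxolane-3-carboxylate | C=CCCCCCCC[C@@H]1OC(=O)[C@@H](C)[C@@H]1C(=O)OC(C)(C)C
F6 | step 2 | [(7-bromoheptyl)oxy](tert-butyl)dimethylsilane | BrCCCCCCCO[Si](C)(C)C(C)(C)C
F7 | step 2 | tert-butyl 11-[(tert-butyldimethylsilyl)oxy]-3-oxoundecanoate | CC(C)(C)[Si](C)(C)OCCCCCCCCC(=O)CC(=O)OC(C)(C)C
F8 | step 2 | tert-butyl (3S)-11-[(tert-butyldimethylsilyl)oxy]-3-hydroxyundecanoate | CC(C)(C)[Si](C)(C)OCCCCCCCC[C@H](O)CC(=O)OC(C)(C)C
F9 | step 2 | tert-butyl (2S,3S)-11-[(tert-butyldimethylsilyl)oxy]-3-hydroxy-2-(prop-2-en-1-yl)undecanoate | CC(C)(C)[Si](C)(C)OCCCCCCCC[C@H](O)[C@H](CC=C)C(=O)OC(C)(C)C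
F10 | step 2 | tert-butyl (2S,3S)-2-{8-[(tert-butyldimethylsilyl)oxy]octyl}-5-hydroxyoxolane-3-carboxylate | CC(C)(C)[Si](C)(C)OCCCCCCCC[C@@H]1OC(O)C[C@@H]1C(=O)OC(C)(C)C
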